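- The teal and amber runs leave us one decision on the next flask: with 0.050 M of starting material charged and the other charges unchanged, we stop at 30 h (Sunday's) or leave it until 50 h (Saturday's).

| setting | teal | amber | Saturday's | Sunday's |
|---|---|---|---|---|
| starting material | 0.025 M | 0.10 M | 0.050 M | 0.050 M |
| reagent | 0.15 M | 0.15 M | 0.150 M | 0.150 M |
| free catalyst | 85 µM | 85 µM | 85 µM | 85 µM |
| impurity | 23 µM | 23 µM | 23 µM | 23 µM |
| remark | run made earlier | run made earlier |  |  |
| time |  |  | 50 h | 30 h |

| run | time / h | product / % | starting material / % |
|---|---|---|---|
| teal | 3.00 | 11 | 91 |
| teal | 6.00 | 23 | 73 |
| teal | 12.0 | 38 | 60 |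
| teal | 20.0 | 53 | 41 |
| teal | 40.0 | 80 | 20 |
| amber | 8.00 | 21 | 79 |
| amber | 15.0 | 37 | 67 |
| amber | 25.0 | 52 | 47 |
| amber | 30.0 | 60 | 39 |
| amber | 40.0 | 72 | 29 |

(readings scatter by 2 percentage points)

- the analysis behind the earlier runs scatters by 2 percentage points, standard deviation
- what may be going on: reagent + free catalyst -> catalyst intermediate A; starting material + catalyst intermediate A <-> catalyst intermediate B; catalyst intermediate B -> free catalyst + product; free catalyst + impurity -> spent catalyst

1. which of the two ends with the higher amount of product, in percent of the starting material charged ("neither" if they lie within 2 percentage points) (Saturday's / Sunday's / neither)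
2. product at the end, in percent of the starting material charged, Saturday's
3. product at the end, in percent of the starting material charged, Sunday's

- Within the scatter, both earlier runs lose a steady proportion of their remaining starting material per hour, the pseudo-first-order pattern, so we read a working rate constant from each last reading, the logarithm of charged over left divided by the time: 0.0402 h⁻¹ for teal and 0.0309 h⁻¹ for amber, so amber, the fuller flask, loses a smaller proportion per hour than teal.
- The new charge is twice teal's and half of amber's, so we treat the shift between the two runs as a small correction to one constant and take the square root of their product, the mid-charge rate constant 0.0353 h⁻¹.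
- Our own reckoning lets [starting material] fall exponentially at that constant, which gives 82.9% product for Saturday's and 65.3% for Sunday's, a gap of 18 percentage points against a margin of 2 points, so we would leave the flask the longer time.
- The forecast, reached by a saturation fit, stands above our reckoning, with 85% for Saturday's and 67% for Sunday's, and names Saturday's as the higher: “The runs are otherwise identical, so Saturday's, which runs longer, ends higher.”
- The simulated flasks give 83.4% for Saturday's and 66.1% for Sunday's, so Saturday's ends higher, as the forecast said.

    reagent + free catalyst → catalyst intermediate A (k = 18100 M⁻¹ h⁻¹)
    starting material + catalyst intermediate A ⇌ catalyst intermediate B (K = 16.0 M⁻¹, k = 765 M⁻¹ h⁻¹)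
    catalyst intermediate B → free catalyst + product (k = 117 h⁻¹)
    free catalyst + impurity → spent catalyst (k = 65600 M⁻¹ h⁻¹)

- Saturday's flask left 16.6% of its starting material, which reads back as 0.0359 h⁻¹ against our 0.0353 h⁻¹. The difference in time is the main reason for the gap: Sunday's flask, given Saturday's time, rises from 66.1% to 83.4%, level with Saturday's, and that equal-time run is what would make the forecast's choice wrong. For Saturday's flask read at 12 h, the mid-charge constant gives 34.5% product, and that neighbour flask stands at 35.4%.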